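**Plan**
Retrosynthesis cuts, in this order: the O–Si bond at C4, the aryl ether bond C8a–O1 of ring C, the C2–H bond (ketone reduction), the C3–C4 bond (aldol of an aryl aldehyde with acetophenone), the triflate S–O bond and the C8–prenyl bond (cross-metathesis back to allyl, Claisen back to an allyl ether).
Forward: ring A comes complete from 2-hydroxy-4,6-dimethoxybenzaldehyde; prenyl is placed on the future C8 (steps 1–3), the phenol is triflated (step 4), the three-carbon chain with the phenyl ring is joined (step 5), and ring C, the only ring built, is closed in step 8.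
Stereochemistry: C4 comes from a si-face-selective Ipc2BCl aldol and C2 from a reagent-controlled CBS reduction; the open-chain (1S,3S) anti pair becomes 2,4-cis (2S,4S) because no carbinol C–O bond is broken afterwards.
Enabling feature: O1 joins aromatic C8a to the carbinol carbon C2, so ring C is the cyclic aryl ether of an anti-1,3-diol. With the C4 oxygen silylated, the C2 hydroxyl is the only one that can reach C8a, through a six-membered ring.

Key step: step 8

Remark on the chemistry: the enol diisopinocampheylborinate made from a methyl ketone with (+)-Ipc2BCl (the reagent from (−)-α-pinene) is assumed to add to the si face of the aldehyde; should the opposite sense be met, the enantiomeric reagent is taken. "Prenyl" means 3-methylbut-2-en-1-yl.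

Step 1
Reactants: 1 2-hydroxy-4,6-dimethoxybenzaldehyde; 2 allyl bromide
Product: 3 2-(allyloxy)-4,6-dimethoxybenzaldehyde
Conditions: K2CO3, DMF, 60 °C
Reagents that add atoms: none
Why: Williamson etherification, in which the phenoxide freed from its hydrogen bond by K2CO3 in DMF is alkylated on oxygen by the primary allylic bromide.

Step 2
Reactants: 3 2-(allyloxy)-4,6-dimethoxybenzaldehyde
Product: 5 3-allyl-2-hydroxy-4,6-dimethoxybenzaldehyde, via allyl dienone 4 (not isolated)
Conditions: N,N-diethylaniline, 195 °C
Reagents that add atoms: none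
Why: aromatic Claisen rearrangement, in which the only free ortho position (C3, between the ether oxygen and a methoxy group) receives the allyl group and the dienone tautomerises to the phenol.

Step 3
Reactants: 5 3-allyl-2-hydroxy-4,6-dimethoxybenzaldehyde; 6 2-methyl-2-butene
Product: 7 2-hydroxy-4,6-dimethoxy-3-prenylbenzaldehyde
Conditions: second-generation Grubbs catalyst RuCl2(H2IMes)(PCy3)(=CHPh) (3 mol%), 2-methyl-2-butene/CH2Cl2, 35 °C, sealed tube
Reagents that add atoms: none
Why: olefin cross-metathesis of a terminal allyl arene with excess 2-methyl-2-butene, a standard way to a prenyl group that is driven by loss of propene and tolerates the phenol and the aldehyde.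

Step 4
Reactants: 7 2-hydroxy-4,6-dimethoxy-3-prenylbenzaldehyde
Product: 8 2-formyl-3,5-dimethoxy-6-prenylphenyl trifluoromethanesulfonate
Conditions: Tf2O, pyridine, CH2Cl2, −10 to 0 °C
Reagents that add atoms: trifluoromethanesulfonic anhydride (Tf2O), O=S(=O)(OS(=O)(=O)C(F)(F)F)C(F)(F)F
Why: O-sulfonylation of the phenol turns the C8a oxygen into the leaving group for step 8, and the aldehyde and the trisubstituted olefin are inert to Tf2O/pyridine in the cold.

Step 5
Reactants: 8 2-formyl-3,5-dimethoxy-6-prenylphenyl trifluoromethanesulfonate; 9 acetophenone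
Product: 12 2-[(1S)-1-hydroxy-3-oxo-3-phenylpropyl]-3,5-dimethoxy-6-prenylphenyl trifluoromethanesulfonate, via enol borinate 10 (not isolated), via boron aldolate 11 (not isolated)
Conditions: 9, (+)-Ipc2BCl, Et3N, Et2O, 0 °C; then 8, −78 to −20 °C; H2O2, MeOH, pH 7 buffer, 0 °C
Reagents that add atoms: none
Why: Paterson boron aldol of a methyl ketone, in which the isopinocampheyl groups on boron steer the enolate to the si face of the aldehyde in a cyclic transition state and so set the (S) carbinol centre (the future C4); a moderate enantiomer ratio is acceptable because step 7 turns the minor enantiomer into a separable diastereomer.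

Step 6
Reactants: 12 2-[(1S)-1-hydroxy-3-oxo-3-phenylpropyl]-3,5-dimethoxy-6-prenylphenyl trifluoromethanesulfonate
Product: 13 2-[(1S)-1-(tert-butyldimethylsilyloxy)-3-oxo-3-phenylpropyl]-3,5-dimethoxy-6-prenylphenyl trifluoromethanesulfonate
Conditions: TBSOTf, 2,6-lutidine, CH2Cl2, −78 to −40 °C
Reagents that add atoms: tert-butyldimethylsilyl trifluoromethanesulfonate (TBSOTf), CC(C)(C)[Si](C)(C)OS(=O)(=O)C(F)(F)F
Why: silylation of a secondary alcohol with a silyl triflate and a hindered pyridine base is faster at low temperature than E1cB loss of the β-oxygen, and it caps the one oxygen that would otherwise sit next to palladium in step 8.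

Step 7
Reactants: 13 2-[(1S)-1-(tert-butyldimethylsilyloxy)-3-oxo-3-phenylpropyl]-3,5-dimethoxy-6-prenylphenyl trifluoromethanesulfonate
Product: 15 2-[(1S,3S)-1-(tert-butyldimethylsilyloxy)-3-hydroxy-3-phenylpropyl]-3,5-dimethoxy-6-prenylphenyl trifluoromethanesulfonate, via catechol borate ester 14 (not isolated)
Conditions: (R)-2-methyl-CBS-oxazaborolidine (0.5 equiv), catecholborane (2 equiv), toluene, −78 to −30 °C; MeOH, then aqueous NaHCO3
Reagents that add atoms: none
Why: Corey–Bakshi–Shibata reduction, in which the (R)-oxazaborolidine places phenyl as the large group and delivers hydride to the re face of the aryl ketone to set the (S) carbinol (the future C2) under reagent control, while catecholborane does not hydroborate the prenyl olefin; the minor aldol enantiomer ends as the syn diastereomer, which chromatography removes.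

Step 8
Reactants: 15 2-[(1S,3S)-1-(tert-butyldimethylsilyloxy)-3-hydroxy-3-phenylpropyl]-3,5-dimethoxy-6-prenylphenyl trifluoromethanesulfonate
Product: 16 (2S,4S)-4-(tert-butyldimethylsilyloxy)-5,7-dimethoxy-8-prenyl-2-phenylchromane
Conditions: Pd(OAc)2 (5 mol%), rac-2-(di-tert-butylphosphino)-1,1'-binaphthyl (7 mol%), Cs2CO3 (1.5 equiv), toluene, 80 °C
Reagents that add atoms: none
Why: Zerovalent palladium, formed in the flask from Pd(OAc)2 and the phosphine, inserts into the C8a–OTf bond, Cs2CO3 turns the one free hydroxyl into a palladium-bound alkoxide, and C–O reductive elimination forms the C8a–O1 bond. The closest known reaction is the palladium-catalysed intramolecular etherification of ortho-(hydroxyalkyl)aryl halides and sulfonates to chromans with bulky di-tert-butyl biaryl phosphines. Ring C (O1–C2–C3–C4–C4a–C8a) closes by aryl–oxygen reductive elimination from a seven-membered aryl(alkoxo)palladium chelate, which contracts to the six-membered pyran. No stereocentre is made, and since neither carbinol C–O bond is broken, (1S,3S) in 15 becomes (2S,4S) in 16, with the cis relation following from the anti diol. The step needs O-arylation to outrun β-hydride elimination of the secondary alkoxide, which the bulky electron-rich ligand secures by speeding reductive elimination, and Cs2CO3 in toluene spares the triflate S–O bond. It also needs the benzylic oxygen next to the palladium-bearing carbon to stay out of the reaction, which the silyl cap secures: a free alkoxide there could form a five-membered chelate, give up hydride to palladium with loss of the triflate, or take over the triflyl group.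

Step 9
Reactants: 16 (2S,4S)-4-(tert-butyldimethylsilyloxy)-5,7-dimethoxy-8-prenyl-2-phenylchromane
Product: 17 (2S,4S)-5,7-dimethoxy-8-prenyl-2-phenylchroman-4-ol
Conditions: TBAF, THF, 0 °C to rt; aqueous NaHCO3 work-up, chromatography on Et3N-deactivated silica
Reagents that add atoms: none
Why: fluoride-induced Si–O cleavage under non-acidic conditions frees the C4 hydroxyl without ionising the electron-rich benzylic C4–O bond, so neither stereocentre, the aryl ether nor the prenyl olefin is touched.

**Compound list**
1 | 2-hydroxy-4,6-dimethoxybenzaldehyde | COc1cc(O)c(C=O)c(OC)c1 | starting material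
2 | allyl bromide | C=CCBr | starting material
3 | 2-(allyloxy)-4,6-dimethoxybenzaldehyde | COc1cc(OCC=C)c(C=O)c(OC)c1 | intermediate
4 | 5-allyl-2,4-dimethoxy-6-oxocyclohexa-1,3-diene-1-carbaldehyde (Claisen dienone, racemic, not isolated) | O=CC1=C(OC)C=C(OC)C(CC=C)C1=O | intermediate
5 | 3-allyl-2-hydroxy-4,6-dimethoxybenzaldehyde | COc1cc(OC)c(C=O)c(O)c1CC=C | intermediate
6 | 2-methyl-2-butene | CC=C(C)C | starting material
7 | 2-hydroxy-4,6-dimethoxy-3-prenylbenzaldehyde | COc1cc(OC)c(C=O)c(O)c1CC=C(C)C | intermediate
8 | 2-formyl-3,5-dimethoxy-6-prenylphenyl trifluoromethanesulfonate | COc1cc(OC)c(C=O)c(OS(=O)(=O)C(F)(F)F)c1CC=C(C)C | intermediate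
9 | acetophenone | CC(=O)c1ccccc1 | starting material
10 | (1-phenylvinyl) diisopinocampheylborinate from (+)-Ipc2BCl (not isolated) | C=C(OB([C@H]1C[C@H]2C[C@@H]([C@@H]1C)C2(C)C)[C@H]1C[C@H]2C[C@@H]([C@@H]1C)C2(C)C)c1ccccc1 | intermediate
11 | O-(diisopinocampheylboryl) derivative of aldol 12 (not isolated) | COc1cc(OC)c([C@@H](OB([C@H]2C[C@H]3C[C@@H]([C@@H]2C)C3(C)C)[C@H]2C[C@H]3C[C@@H]([C@@H]2C)C3(C)C)CC(=O)c2ccccc2)c(OS(=O)(=O)C(F)(F)F)c1CC=C(C)C | intermediate
12 | 2-[(1S)-1-hydroxy-3-oxo-3-phenylpropyl]-3,5-dimethoxy-6-prenylphenyl trifluoromethanesulfonate | COc1cc(OC)c([C@@H](O)CC(=O)c2ccccc2)c(OS(=O)(=O)C(F)(F)F)c1CC=C(C)C | intermediate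
13 | 2-[(1S)-1-(tert-butyldimethylsilyloxy)-3-oxo-3-phenylpropyl]-3,5-dimethoxy-6-prenylphenyl trifluoromethanesulfonate | COc1cc(OC)c([C@@H](O[Si](C)(C)C(C)(C)C)CC(=O)c2ccccc2)c(OS(=O)(=O)C(F)(F)F)c1CC=C(C)C | intermediate
14 | O-(1,3,2-benzodioxaborol-2-yl) derivative of alcohol 15 (not isolated) | COc1cc(OC)c([C@@H](O[Si](C)(C)C(C)(C)C)C[C@H](OB2Oc3ccccc3O2)c2ccccc2)c(OS(=O)(=O)C(F)(F)F)c1CC=C(C)C | intermediate
15 | 2-[(1S,3S)-1-(tert-butyldimethylsilyloxy)-3-hydroxy-3-phenylpropyl]-3,5-dimethoxy-6-prenylphenyl trifluoromethanesulfonate | COc1cc(OC)c([C@@H](O[Si](C)(C)C(C)(C)C)C[C@H](O)c2ccccc2)c(OS(=O)(=O)C(F)(F)F)c1CC=C(C)C | intermediate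
16 | (2S,4S)-4-(tert-butyldimethylsilyloxy)-5,7-dimethoxy-8-prenyl-2-phenylchromane | COc1cc(OC)c2c(c1CC=C(C)C)O[C@H](c1ccccc1)C[C@@H]2O[Si](C)(C)C(C)(C)C | intermediate
17 | (2S,4S)-5,7-dimethoxy-8-prenyl-2-phenylchroman-4-ol | COc1cc(OC)c2c(c1CC=C(C)C)O[C@H](c1ccccc1)C[C@@H]2O | target

**Step count:** 9 steps in total; longest linear sequence 9 steps.

**Steps most likely to fail**

Step 8. Oxidative addition into the doubly ortho-substituted C8a–OTf bond may be slow. The palladium alkoxide may lose β-hydride, with net reduction of the triflate and oxidation of the carbinol. Base may cleave the triflate S–O bond, or the silyl group may move between the two oxygens. The fallback closes the same ring from the other end of the ether oxygen. It sets out from 13. Reduction with the (S)-configured oxazaborolidine and catecholborane should give the syn alcohol 2-[(1S,3R)-1-(tert-butyldimethylsilyloxy)-3-hydroxy-3-phenylpropyl]-3,5-dimethoxy-6-prenylphenyl trifluoromethanesulfonate F1. Et4NOH in dioxane then cleaves the aryl triflate to the phenol (1R,3S)-3-(tert-butyldimethylsilyloxy)-3-(2-hydroxy-4,6-dimethoxy-3-prenylphenyl)-1-phenylpropan-1-ol F2. Mitsunobu cyclisation (PPh3, DIAD, THF, 0 °C) forms O1–C2 with inversion at the carbinol carbon and comes back to the route at 16.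

Step 5. The bulky enol borinate may add slowly to the 2,6-disubstituted aldehyde, facial selectivity may be poor, or the aldol may dehydrate to the enone on work-up. The fallback gives up enantioselection in the aldol and lets the reduction sort the enantiomers. It sets out from 8. The lithium enolate of 9 (LiN(iPr)2, THF, −78 °C) should give the racemic aldol 2-(1-hydroxy-3-oxo-3-phenylpropyl)-3,5-dimethoxy-6-prenylphenyl trifluoromethanesulfonate F3. Silylation as in step 6 gives the racemic silyl ether 2-[1-(tert-butyldimethylsilyloxy)-3-oxo-3-phenylpropyl]-3,5-dimethoxy-6-prenylphenyl trifluoromethanesulfonate F4. The reduction of step 7 then converts the two enantiomers into diastereomers, 15 and the syn isomer 2-[(1R,3S)-1-(tert-butyldimethylsilyloxy)-3-hydroxy-3-phenylpropyl]-3,5-dimethoxy-6-prenylphenyl trifluoromethanesulfonate F5. These are separated by chromatography and the route is rejoined at 15, at the cost of half the material.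

Step 6. The β-oxygen may be lost by E1cB elimination to the enone, or silylation of the crowded carbinol may stay incomplete. The fallback combines protection and reduction in one operation. It sets out from 12. An Evans–Tishchenko reduction (SmI2 cat., isobutyraldehyde, THF, −10 °C) reduces the ketone by intramolecular hydride transfer within the samarium-bound hemiacetal and leaves the aldol oxygen acylated, giving the anti monoester (1S,3S)-3-hydroxy-1-[4,6-dimethoxy-3-prenyl-2-(trifluoromethanesulfonyloxy)phenyl]-3-phenylpropyl 2-methylpropanoate F6. Cyclisation under the conditions of step 8 should give the ester (2S,4S)-5,7-dimethoxy-8-prenyl-2-phenylchroman-4-yl 2-methylpropanoate F7. K2CO3 in methanol removes the ester and arrives at 17. Acyl migration to the free hydroxyl under base is the weak point of this detour.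

**Further compounds**
F1 | step 8 | 2-[(1S,3R)-1-(tert-butyldimethylsilyloxy)-3-hydroxy-3-phenylpropyl]-3,5-dimethoxy-6-prenylphenyl trifluoromethanesulfonate | COc1cc(OC)c([C@@H](O[Si](C)(C)C(C)(C)C)C[C@@H](O)c2ccccc2)c(OS(=O)(=O)C(F)(F)F)c1CC=C(C)C
F2 | step 8 | (1R,3S)-3-(tert-butyldimethylsilyloxy)-3-(2-hydroxy-4,6-dimethoxy-3-prenylphenyl)-1-phenylpropan-1-ol | COc1cc(OC)c([C@@H](O[Si](C)(C)C(C)(C)C)C[C@@H](O)c2ccccc2)c(O)c1CC=C(C)C
F3 | step 5 | racemic 2-(1-hydroxy-3-oxo-3-phenylpropyl)-3,5-dimethoxy-6-prenylphenyl trifluoromethanesulfonate | COc1cc(OC)c(C(O)CC(=O)c2ccccc2)c(OS(=O)(=O)C(F)(F)F)c1CC=C(C)C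
F4 | step 5 | racemic 2-[1-(tert-butyldimethylsilyloxy)-3-oxo-3-phenylpropyl]-3,5-dimethoxy-6-prenylphenyl trifluoromethanesulfonate | COc1cc(OC)c(C(O[Si](C)(C)C(C)(C)C)CC(=O)c2ccccc2)c(OS(=O)(=O)C(F)(F)F)c1CC=C(C)C
F5 | step 5 | 2-[(1R,3S)-1-(tert-butyldimethylsilyloxy)-3-hydroxy-3-phenylpropyl]-3,5-dimethoxy-6-prenylphenyl trifluoromethanesulfonate | COc1cc(OC)c([C@H](O[Si](C)(C)C(C)(C)C)C[C@H](O)c2ccccc2)c(OS(=O)(=O)C(F)(F)F)c1CC=C(C)C
F6 | step 6 | (1S,3S)-3-hydroxy-1-[4,6-dimethoxy-3-prenyl-2-(trifluoromethanesulfonyloxy)phenyl]-3-phenylpropyl 2-methylpropanoate | COc1cc(OC)c([C@@H](OC(=O)C(C)C)C[C@H](O)c2ccccc2)c(OS(=O)(=O)C(F)(F)F)c1CC=C(C)C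
F7 | step 6 | (2S,4S)-5,7-dimethoxy-8-prenyl-2-phenylchroman-4-yl 2-methylpropanoate | COc1cc(OC)c2c(c1CC=C(C)C)O[C@H](c1ccccc1)C[C@@H]2OC(=O)C(C)C
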